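**Retrosynthetic overview**
1. The chain is numbered C1(OH)–C2–C3–C4, with ring A on C1 and ring B on C3. C3 carries ring B, methyl C4 and C2, and it sits ortho to the 2-methoxy oxygen of ring B. An aryl allyl ether [3,3] shift leaves exactly this ortho-oxygen and allylic-carbon pair.
2. C1–OH comes from C1–B, which comes from the (E)-C1=C2 styrene by ligand-controlled copper hydride hydroboration and oxidation. This sets C1.
3. C1=C2 comes from cross-metathesis of 2,4,5-trimethoxystyrene (ring A) with the propenyl stub of the O-methylated rearrangement product.
4. The ring B–C3 bond comes from the aromatic Claisen shift of the (R,E)-pent-3-en-2-yl ether of 3,4-dimethoxyphenol, which sets C3 by 1,3-chirality transfer. The ether comes from Mitsunobu inversion of lipase-resolved (S)-alcohol.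
5. No ring is formed. Rings A and B are both bought as arenes.

Key step: step 3

Assumption: the sense of induction in step 7 is assigned by analogy with simple (E)-β-alkylstyrenes, for which the (S)-ligand is taken to give the (R)-benzylic boronate; the C1 configuration is to be verified on 13, and if it proves opposite the (R)-ligand is used with no other change.

**Step 1**
Reactants: 1 rac-(E)-pent-3-en-2-ol
Product: 2 (2S,3E)-pent-3-en-2-ol
Conditions: Novozym 435 (immobilised Candida antarctica lipase B), vinyl acetate (0.6 equiv), pentane, 25 °C, stopped just past half conversion; filtration, chromatography (pentane/Et2O)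
Reagents that add atoms: none
Why: Lipase-catalysed kinetic resolution by irreversible transesterification, in which the enzyme should acylate the (R)-alcohol much faster (methyl is the medium substituent, propenyl the large one), so running slightly past half conversion should leave 2 in high enantiomeric purity without making a new stereocentre.

**Step 2**
Reactants: 2 (2S,3E)-pent-3-en-2-ol; 3 3,4-dimethoxyphenol
Product: 4 4-[(2R,3E)-pent-3-en-2-yloxy]-1,2-dimethoxybenzene
Conditions: PPh3, DIAD, toluene, −20 to 0 °C
Reagents that add atoms: none
Why: Mitsunobu etherification, in which phenoxide displaces the activated secondary hydroxyl in an SN2 manner with inversion (S to R), and the cold, weakly polar medium holds back ionisation and SN2′ attack, which on this 1,3-dimethylallyl unit would give the same constitution with lower enantiopurity.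

**Step 3**
Reactants: 4 4-[(2R,3E)-pent-3-en-2-yloxy]-1,2-dimethoxybenzene
Product: 6 4,5-dimethoxy-2-[(2S,3E)-pent-3-en-2-yl]phenol, via ortho-dienone 5 (not isolated)
Conditions: PhNEt2 (degassed), 175 °C, sealed tube, Ar; silica chromatography
Reagents that add atoms: none
Why: Heating triggers a one-step [3,3]-sigmatropic shift (thermal aromatic Claisen rearrangement of an enantioenriched secondary (E)-allyl aryl ether, a known reaction type with 1,3-chirality transfer), in which the O–C2′ bond breaks while ring carbon C6 of the ether (phenol numbering) bonds to the alkene terminus C4′, and dienone 5 then enolises to phenol 6. No ring is closed, because the six-membered array exists only in the transition state. The carbinol centre of 4 controls the new benzylic centre (C3 of the target): in the chair with the carbinol methyl equatorial, the aryl carbon arrives on the allyl face that oxygen is leaving, so (R,E)-4 should give (S,E)-6, and the ring stereocentre of 5 is erased on enolisation. The minor chair with that methyl axial leads to the (R,Z)-isomer, so alkene geometry turns into enantiopurity once the stub is cut off, and the Z-alkene is therefore removed after step 4. The step also needs attack at C6 rather than C2; C2 is wedged between the ether oxygen and the 3-methoxy group and must accept a branched carbon, which is a strong bias but not a complete block, so any C2 isomer is removed on silica. The basic, non-ionising solvent holds back C–O heterolysis, which would racemise the symmetrically substituted allyl unit, and exclusion of air protects the oxidation-prone phenol.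

**Step 4**
Reactants: 6 4,5-dimethoxy-2-[(2S,3E)-pent-3-en-2-yl]phenol
Product: 7 1,2,4-trimethoxy-5-[(2S,3E)-pent-3-en-2-yl]benzene
Conditions: MeI, K2CO3, acetone, reflux; chromatography on AgNO3-impregnated silica
Reagents that add atoms: iodomethane, CI
Why: Williamson O-methylation turns the freed oxygen into the third methoxy group of ring B, carbonate is far too weak to deprotonate the benzylic-allylic C–H so C3 is untouched, and argentation chromatography at this less oxidation-sensitive stage removes the Z-alkene that carries the wrong C3 configuration.

**Step 5**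
Reactants: 8 2,4,5-trimethoxybenzaldehyde
Product: 9 1-ethenyl-2,4,5-trimethoxybenzene (2,4,5-trimethoxystyrene)
Conditions: Ph3PCH3Br, KOtBu, THF, 0 °C to rt
Reagents that add atoms: methyltriphenylphosphonium bromide, C[P+](c1ccccc1)(c1ccccc1)c1ccccc1.[Br-]
Why: Wittig methylenation with the non-stabilised ylide is general for electron-rich benzaldehydes, and 9 is kept cold and acid-free and used promptly because it polymerises easily.

**Step 6**
Reactants: 7 1,2,4-trimethoxy-5-[(2S,3E)-pent-3-en-2-yl]benzene; 9 1-ethenyl-2,4,5-trimethoxybenzene (3 equiv)
Product: 10 (1E,3S)-1,3-bis(2,4,5-trimethoxyphenyl)but-1-ene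
Conditions: second-generation Hoveyda–Grubbs catalyst (5 mol %), 1,4-benzoquinone (10 mol %), toluene, 60 °C, slow Ar purge
Reagents that add atoms: none
Why: Olefin cross-metathesis exchanges the ethylidene end of 7 for the arylmethylidene of 9 with loss of propene, the conjugated 1,2-disubstituted product should form as the E-isomer under thermodynamic control, excess 9 offsets its self-metathesis, and benzoquinone suppresses ruthenium hydride alkene migration so that C3 keeps its configuration.

**Step 7**
Reactants: 10 (1E,3S)-1,3-bis(2,4,5-trimethoxyphenyl)but-1-ene; 11 pinacolborane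
Product: 12 2-[(1R,3S)-1,3-bis(2,4,5-trimethoxyphenyl)butyl]-4,4,5,5-tetramethyl-1,3,2-dioxaborolane
Conditions: CuCl (5 mol %), NaOtBu (10 mol %), (S)-DTBM-SEGPHOS (5.5 mol %), toluene, rt to 40 °C
Reagents that add atoms: none
Why: Copper hydride catalysed enantioselective hydroboration of a β-alkyl vinylarene, in which syn hydrocupration places copper on benzylic C1 next to ring A and hydrogen on C2, the bulky chiral bisphosphine selects the alkene face, and exchange with the B–H bond of 11 proceeds with retention to give the (1R)-boronate while C3 is a spectator.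

**Step 8**
Reactants: 12 2-[(1R,3S)-1,3-bis(2,4,5-trimethoxyphenyl)butyl]-4,4,5,5-tetramethyl-1,3,2-dioxaborolane
Product: 13 (1R,3S)-1,3-bis(2,4,5-trimethoxyphenyl)butan-1-ol (target)
Conditions: 30 % aq H2O2, 2 M NaOH, THF, 0 °C; neutral work-up, Et3N-deactivated silica
Reagents that add atoms: hydrogen peroxide, OO
Why: Boronate oxidation by hydroperoxide addition and 1,2-migration of carbon from boron to oxygen goes with retention, so (1R)-12 gives (1R)-13, and acid is excluded from work-up and chromatography because a carbinol next to a trimethoxyphenyl ring ionises easily.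

**Compound list**
1 | rac-(E)-pent-3-en-2-ol | C/C=C/C(C)O | starting material
2 | (2S,3E)-pent-3-en-2-ol | C/C=C/[C@H](C)O | intermediate
3 | 3,4-dimethoxyphenol | COc1ccc(O)cc1OC | starting material
4 | 4-[(2R,3E)-pent-3-en-2-yloxy]-1,2-dimethoxybenzene | C/C=C/[C@@H](C)Oc1ccc(OC)c(OC)c1 | intermediate
5 | (6S)-3,4-dimethoxy-6-[(2S,3E)-pent-3-en-2-yl]cyclohexa-2,4-dien-1-one (not isolated) | C/C=C/[C@H](C)[C@H]1C=C(OC)C(OC)=CC1=O | intermediate
6 | 4,5-dimethoxy-2-[(2S,3E)-pent-3-en-2-yl]phenol | C/C=C/[C@H](C)c1cc(OC)c(OC)cc1O | intermediate
7 | 1,2,4-trimethoxy-5-[(2S,3E)-pent-3-en-2-yl]benzene | C/C=C/[C@H](C)c1cc(OC)c(OC)cc1OC | intermediate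
8 | 2,4,5-trimethoxybenzaldehyde | COc1cc(OC)c(C=O)cc1OC | starting material
9 | 1-ethenyl-2,4,5-trimethoxybenzene | C=Cc1cc(OC)c(OC)cc1OC | intermediate
10 | (1E,3S)-1,3-bis(2,4,5-trimethoxyphenyl)but-1-ene | COc1cc(OC)c(/C=C/[C@H](C)c2cc(OC)c(OC)cc2OC)cc1OC | intermediate
11 | pinacolborane | CC1(C)OBOC1(C)C | starting material
12 | 2-[(1R,3S)-1,3-bis(2,4,5-trimethoxyphenyl)butyl]-4,4,5,5-tetramethyl-1,3,2-dioxaborolane | COc1cc(OC)c([C@H](B2OC(C)(C)C(C)(C)O2)C[C@H](C)c3cc(OC)c(OC)cc3OC)cc1OC | intermediate
13 | (1R,3S)-1,3-bis(2,4,5-trimethoxyphenyl)butan-1-ol | COc1cc(OC)c([C@H](O)C[C@H](C)c2cc(OC)c(OC)cc2OC)cc1OC | target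

Total step count: 8
Longest linear sequence: 7 steps (1, 2, 3, 4, 6, 7, 8)

**Three steps most likely to fail**

**Step 6 (cross-metathesis).**
- Risk: the alkene of 7 is internal and branched at its allylic carbon. Styrene 9 can tie up ruthenium as an ortho-methoxy-chelated benzylidene and can consume itself by self-metathesis, so turnover may stall. Alkene migration towards ring B would also erase C3.
- Fallback: this sets out from 7 and returns at 10. It replaces metathesis by cleavage, olefination and cross-coupling.
  - Dihydroxylation (OsO4 cat., NMO, acetone/H2O) gives (4R)-4-(2,4,5-trimethoxyphenyl)pentane-2,3-diol F1.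
  - NaIO4 cleavage gives (2R)-2-(2,4,5-trimethoxyphenyl)propanal F2. The spatial arrangement at C3 is unchanged and only the descriptor changes by priority. F2 is used crude because loss of configuration by enolisation is possible.
  - The non-basic Takai olefination (CHI3, CrCl2, THF, 0 °C) gives 1-[(2S,3E)-4-iodobut-3-en-2-yl]-2,4,5-trimethoxybenzene F3.
  - Suzuki–Miyaura coupling with commercial 2,4,5-trimethoxyphenylboronic acid (Pd(PPh3)4, aq K2CO3, DME, 60 °C) gives 10 with retention of alkene geometry.

**Step 7 (copper hydride hydroboration).**
- Risk: hydrocupration of a very electron-rich, ortho-substituted and β-branched vinylarene may be sluggish. Facial selectivity may drop if the ligand and the C3 centre are mismatched, and the benzylic boronate may undergo protodeboronation.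
- Fallback: this sets out from 10 and returns at 13. It sets C1 by reagent-controlled ketone reduction instead.
  - Mukaiyama hydration (Mn(dpm)3 cat., PhSiH3, O2, iPrOH, 0 °C to rt) places oxygen on C1 through the radical stabilised by ring A. It gives (3S)-1,3-bis(2,4,5-trimethoxyphenyl)butan-1-ol F4 as a mixture of C1 epimers.
  - Dess–Martin periodinane (NaHCO3, CH2Cl2) gives (3S)-1,3-bis(2,4,5-trimethoxyphenyl)butan-1-one F5, in which C3 is β to the carbonyl and not enolisable.
  - Corey–Bakshi–Shibata reduction ((S)-Me-CBS oxazaborolidine cat., BH3·SMe2, THF, −20 °C) should deliver hydride to the face that gives the (R)-aryl carbinol 13.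

**Step 3 (aromatic Claisen rearrangement).**
- Risk: chirality transfer may be incomplete, through the axial-methyl chair or through C–O ionisation. Competing attack at C2 and thermal elimination of the ether to phenol and diene would also cost material or enantiopurity.
- Fallback: this sets out from 2 and returns at 7. It forms the same ring B–C3 bond by copper-mediated anti-SN2′ allylic arylation.
  - Alcohol 2 is esterified (picolinic acid, DCC, DMAP, CH2Cl2) to (2S,3E)-pent-3-en-2-yl pyridine-2-carboxylate F6.
  - Commercial 1-bromo-2,4,5-trimethoxybenzene with Mg turnings (LiCl, THF) gives (2,4,5-trimethoxyphenyl)magnesium bromide F7.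
  - F7 with CuBr·SMe2 (THF, −40 to 0 °C) should attack the alkene terminus anti to the chelated picolinate. The (S)-ester then gives (S,E)-7 directly, bypassing 4, 5 and 6.

**Further compounds**
F1 | step 6 | (4R)-4-(2,4,5-trimethoxyphenyl)pentane-2,3-diol (syn-diol, both facial isomers) | CC(O)C(O)[C@H](C)c1cc(OC)c(OC)cc1OC
F2 | step 6 | (2R)-2-(2,4,5-trimethoxyphenyl)propanal | O=C[C@H](C)c1cc(OC)c(OC)cc1OC
F3 | step 6 | 1-[(2S,3E)-4-iodobut-3-en-2-yl]-2,4,5-trimethoxybenzene | I/C=C/[C@H](C)c1cc(OC)c(OC)cc1OC
F4 | step 7 | (3S)-1,3-bis(2,4,5-trimethoxyphenyl)butan-1-ol (C1 epimers) | COc1cc(OC)c(C(O)C[C@H](C)c2cc(OC)c(OC)cc2OC)cc1OC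
F5 | step 7 | (3S)-1,3-bis(2,4,5-trimethoxyphenyl)butan-1-one | COc1cc(OC)c(C(=O)C[C@H](C)c2cc(OC)c(OC)cc2OC)cc1OC
F6 | step 3 | (2S,3E)-pent-3-en-2-yl pyridine-2-carboxylate | C/C=C/[C@H](C)OC(=O)c1ccccn1
F7 | step 3 | (2,4,5-trimethoxyphenyl)magnesium bromide | COc1cc(OC)c([Mg]Br)cc1OC
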